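## The problem

Compound 21 is a (2S)-flavanone. Ring A, substituted everywhere except C8, is fused to the dihydropyranone ring C, and ring B hangs from C2, the only stereocentre. No other element in the molecule can steer C2, and C2 is fragile. It is the β-carbon of an aryl ketone and carries an aryloxy leaving group, so base opens ring C to the 2'-hydroxychalcone and recloses it without control, and the para-methoxy group of ring B makes the C2–O1 bond ionisable in strong acid. Ring A poses a regiochemical question: the two oxygens ortho to the acyl carbon C4a differ only in their neighbours (prenyl at C6, hydrogen at C8), and the one next to hydrogen must become O1, otherwise the 8-prenyl isomer results. Ring B needs an (E)-geranyl chain at C2', wedged between the C1' attachment and the 3'-oxygen. The prenyl and geranyl groups bring three electron-rich trisubstituted alkenes, two of them beside phenolic oxygens, which rules out hydrogenation, electrophilic oxidants and hot strong acid. The handle is that C2–C3–C4(=O) is the saturated form of a chalcone enone, the one electron-poor alkene of the skeleton. An oxirane across C2 and C3 fixes the configuration at C2, leaves at C3 an oxygen α to the C4 carbonyl that electron transfer can remove, and offers C2 to the ring A oxygen six atoms away for a 6-endo closure of ring C.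

## Retrosynthesis

Protecting groups. Target 21 is traced to its bis(methoxymethyl) ether 20 by cutting the two O–CH2 acetal bonds. The acetal ethers are stable to the bases used earlier and fall in dilute acid, so the last step exposes the free 5-hydroxyflavanone to no base.

C3–O bond. An oxygen is put back on C3, which leads from 20 to the acetate 19 and the trans-dihydroflavonol 18. A direct asymmetric oxa-Michael closure of a 2'-hydroxychalcone is reversible and poorly controlled for unactivated substrates. In 18 a second stereocentre stands next to C2 and holds the ring closure trans. The forward reaction must cleave an α-acyloxy ketone reductively without disturbing C2.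

O1–C2 bond. Cutting the ring C ether bond of 18 gives the 2'-hydroxy epoxy ketone 17 and, with the phenol masked, the silyl ether 16. The forward step is a 6-endo opening of the oxirane at its benzylic carbon with inversion. It needs this one phenol set free by fluoride while the other ring A oxygen stays an acetal ether, and it needs neutral-to-acidic conditions, because a phenoxide prefers the α-carbon and the five-membered ring.

Oxirane C–O bonds (the key cut). Removing the oxirane oxygen of 16 gives the achiral (E)-chalcone 15. Dihydroxylation or electrophilic epoxidation would attack the prenyl and geranyl alkenes first. A nucleophilic peroxide on a poly-leucine helix touches only the enone and sets both stereocentres in one operation.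

Cα=Cβ bond. The enone of 15, made by silylation of the hydroxychalcone 14, is cut into the ring A methyl ketone 5 and the ring B aldehyde 13, two halves of similar size. The silyl group is added after the condensation because aryl silyl ethers do not survive aqueous hydroxide. The forward reaction is a Claisen–Schmidt condensation that tolerates the chelated phenol of 5.

Aryl–prenyl bond. The prenyl group of 5 is traced to the O-prenyl ether 4, made from the mono-acetal 2, the symmetric dihydroxy ketone 1 and prenyl bromide 3. A para-Claisen shift moves the chain to the carbon para to the ether oxygen. The phenol it releases is therefore the one remote from prenyl, the future O1, and the acetal ether placed on 1 at the outset ends up beside the prenyl group. Direct C-prenylation of 1 or an ortho-Claisen shift would leave the two oxygens undifferentiated or free the wrong one.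

Aryl–geranyl bond. Aldehyde 13 comes from its dimethyl acetal 12, which is cut at the C2–CH2 bond into an aryl nucleophile (10, then 11) and geranyl bromide 9. The nucleophile is made from bromide 8, which derives from 7 and from the purchasable bromophenol aldehyde 6. The bromine marks C2 unambiguously. A Claisen shift of an O-geranyl ether would give the branched chain.

## Roads not taken

Alternative 1: The C2–C3 bond is cut, leading to the racemic enol acetal A1, a 2-aryl-4-methylidene-1,3-benzodioxine. In the forward step a confined chiral Brønsted acid ionises the acetal C–O bond and the enol carbon attacks the oxocarbenium carbon (Petasis–Ferrier rearrangement), giving flavanone A2 with C2 set.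
- Merits: C2 is made in the ring-closing event by catalysis, a racemic precursor converges to one enantiomer, no base is involved, and no oxygen has to be added to C3 and removed again. In step count after the key step this road is clearly better.
- Weak points: a very strong acid meets a prenyl group flanked by oxygens. Asymmetric induction in this ring size and substrate class is not established. A2 has no geranyl group, so the chain would have to go on afterwards at the carbon between C1' and the 3'-oxygen of a base-sensitive flavanone, where neither metalation nor phenoxide C-alkylation is selective. A1 also needs a methylenation of a benzodioxinone.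
- Against this the chosen plan sets an asymmetric step of known behaviour that accepts the complete carbon skeleton with all three alkenes in place.

Alternative 2: The C4a–C8a bond of ring A is cut, so the arene is built from the pyranone A3, which masks a tetraketide. An alkoxide opens the lactone and the doubly activated methylene condenses onto the new ester (Claisen condensation), giving chalcone A4.
- Merits: the oxygenation and prenyl pattern of ring A is written into an open chain, ring A needs no protecting groups, and the same aldehyde serves as in the chosen plan.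
- Weak points: the key step creates no stereocentre. A4 has both ortho hydroxyls free and they differ only by the prenyl neighbour, so ring C closure would give 6- and 8-prenyl flavanones with no control at C2. A3 is many steps from simple materials, whereas the arene of the chosen plan is bought.
- The chosen plan passes through the same chalcone stage with the two oxygens already told apart and the enone ready for an asymmetric step.

Alternative 3: The O1–C8a and C4–C4a bonds are cut. A fluoride source releases the aryne from silyl triflate A5, the carboxylate of the (R)-β-silyloxy acid A6 adds to the aryne carbon remote from the acetal ether, and the aryl anion takes over the acyl group, giving the ortho-hydroxyaryl ketone A7.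
- Merits: the union is convergent, the oxygen-bearing stereocentre is set early by standard asymmetric carbonyl chemistry, and A7 emerges with the right phenol free. An inverting Mitsunobu closure would reach the 2S series with no C3 oxygen to handle, so after the union this road is at least as short as the chosen one.
- Weak points: A5 is a pentasubstituted arene with silyl and triflate groups and needs a long preparation. Acyl transfer competes with protonation of the aryl anion. Fluoride threatens the silyl ether, and A7 can lose silanolate to give the chalcone. The Mitsunobu closure at a para-methoxybenzylic carbinol can ionise, with no second stereocentre to correct the result.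
- The chosen plan sets against the shorter endgame a ring closure guarded by C3 and starting materials that are two purchasable arenes.

Key step: step 9

Assumption: poly-L-leucine is taken to give the same (2R,3S) sense with 15 as with the parent chalcone; if the sense is opposite, poly-D-leucine is used and nothing else changes.

## Route

Step 1
Reactants: 1 1-(2,6-dihydroxy-4-methoxyphenyl)ethan-1-one
Product: 2 1-[2-hydroxy-4-methoxy-6-(methoxymethoxy)phenyl]ethan-1-one
Conditions: MOMCl (1.05 equiv), i-Pr2NEt, CH2Cl2, 0 °C → rt
Reagents that add atoms: chloromethyl methyl ether, COCCl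
Why: Acetal ether formation at one of two equivalent phenols; after the first etherification the remaining hydroxyl is locked in the hydrogen bond to the acetyl carbonyl and reacts much more slowly, so one equivalent should stop at 2.

Step 2
Reactants: 2 1-[2-hydroxy-4-methoxy-6-(methoxymethoxy)phenyl]ethan-1-one; 3 1-bromo-3-methylbut-2-ene (prenyl bromide)
Product: 4 1-[4-methoxy-2-(methoxymethoxy)-6-(3-methylbut-2-en-1-yloxy)phenyl]ethan-1-one
Conditions: K2CO3, acetone, reflux
Reagents that add atoms: none
Why: Williamson ether synthesis at the chelated phenol; carbonate in refluxing acetone is the standard way to O-allylate 2-hydroxyacetophenones, and the acetal ether and ketone are inert.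

Step 3
Reactants: 4 1-[4-methoxy-2-(methoxymethoxy)-6-(3-methylbut-2-en-1-yloxy)phenyl]ethan-1-one
Product: 5 1-[6-hydroxy-4-methoxy-2-(methoxymethoxy)-3-(3-methylbut-2-en-1-yl)phenyl]ethan-1-one
Conditions: PhNEt2, 200 °C, degassed, sealed vessel
Reagents that add atoms: none
Why: Aromatic para-Claisen (Claisen–Cope) rearrangement: a [3,3] shift to an ortho carbon with allyl inversion, then a second [3,3] shift to the para carbon, restores the linear prenyl group, and tautomerisation gives the phenol; this outcome is known for 2-prenyloxy-4,6-dialkoxyacetophenones. The hydroxyl set free is the one remote from the prenyl group, which is the oxygen that must become O1.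

Step 4
Reactants: 6 2-bromo-3-hydroxy-4-methoxybenzaldehyde
Product: 7 2-bromo-3-(dimethoxymethyl)-6-methoxyphenol
Conditions: HC(OMe)3, MeOH, p-TsOH (cat.), rt; Et3N quench
Reagents that add atoms: trimethyl orthoformate, COC(OC)OC; methanol, CO
Why: Acid-catalysed acetalisation with orthoformate as water scavenger masks the aldehyde against the organolithium of step 6; it is done before the acetal ether goes on the phenol so that this acid-labile group never meets acidic methanol.

Step 5
Reactants: 7 2-bromo-3-(dimethoxymethyl)-6-methoxyphenol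
Product: 8 2-bromo-1-(dimethoxymethyl)-4-methoxy-3-(methoxymethoxy)benzene
Conditions: MOMCl, i-Pr2NEt, CH2Cl2, 0 °C → rt
Reagents that add atoms: chloromethyl methyl ether, COCCl
Why: Methoxymethyl protection of the phenol under basic conditions, to which the dimethyl acetal is inert; the group matches the one on ring A so that a single operation removes both at the end.

Step 6
Reactants: 8 2-bromo-1-(dimethoxymethyl)-4-methoxy-3-(methoxymethoxy)benzene; 9 (2E)-1-bromo-3,7-dimethylocta-2,6-diene (geranyl bromide)
Product: 13 2-[(2E)-3,7-dimethylocta-2,6-dien-1-yl]-4-methoxy-3-(methoxymethoxy)benzaldehyde, via aryllithium 10 (not isolated), via arylcopper 11 (not isolated), via geranylated dimethyl acetal 12 (not isolated)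
Conditions: n-BuLi (1.05 equiv), THF, −78 °C; CuBr·SMe2, −78 → −40 °C; 9, −40 → 0 °C; then 1 M HCl, THF, 0 °C
Reagents that add atoms: water, O (carbonyl oxygen of 13); n-butyllithium, [Li]CCCC, and CuBr·SMe2, [Cu]Br.CSC, supply only the metal atoms of 10 and 11
Why: Bromine–lithium exchange fixes the nucleophilic site at C2, between two groups that chelate lithium; transmetalation to copper and SN2 allylation with the primary allylic bromide give the linear (E)-geranyl arene, a standard way to geranylate arenes. Dilute acid in the work-up hydrolyses the dimethyl acetal much faster than the aryl acetal ether.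

Step 7
Reactants: 5 1-[6-hydroxy-4-methoxy-2-(methoxymethoxy)-3-(3-methylbut-2-en-1-yl)phenyl]ethan-1-one; 13 2-[(2E)-3,7-dimethylocta-2,6-dien-1-yl]-4-methoxy-3-(methoxymethoxy)benzaldehyde
Product: 14 (2E)-3-{2-[(2E)-3,7-dimethylocta-2,6-dien-1-yl]-4-methoxy-3-(methoxymethoxy)phenyl}-1-[6-hydroxy-4-methoxy-2-(methoxymethoxy)-3-(3-methylbut-2-en-1-yl)phenyl]prop-2-en-1-one
Conditions: KOH, EtOH–H2O, rt; cold dilute HCl to pH 6
Reagents that add atoms: none
Why: Claisen–Schmidt aldol condensation; only the methyl ketone can enolise, the aldehyde cannot, and E1cB dehydration gives the (E)-enone. In strong base the product rests as the chalcone phenoxide, and cold neutralisation avoids closure to the racemic flavanone.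

Step 8
Reactants: 14 (2E)-3-{2-[(2E)-3,7-dimethylocta-2,6-dien-1-yl]-4-methoxy-3-(methoxymethoxy)phenyl}-1-[6-hydroxy-4-methoxy-2-(methoxymethoxy)-3-(3-methylbut-2-en-1-yl)phenyl]prop-2-en-1-one
Product: 15 (2E)-3-{2-[(2E)-3,7-dimethylocta-2,6-dien-1-yl]-4-methoxy-3-(methoxymethoxy)phenyl}-1-[4-methoxy-2-(methoxymethoxy)-3-(3-methylbut-2-en-1-yl)-6-(triisopropylsilyloxy)phenyl]prop-2-en-1-one
Conditions: TIPSCl, imidazole, DMAP (cat.), DMF, rt → 40 °C
Reagents that add atoms: chlorotriisopropylsilane, CC(C)[Si](Cl)(C(C)C)C(C)C
Why: Silylation of the only free hydroxyl; the bulky silyl ether keeps a phenoxide from forming in step 9 and is later removed by fluoride without touching the acetal ethers. It is installed after step 7 because aryl silyl ethers do not survive the hydroxide of the condensation.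

Step 9
Reactants: 15 (2E)-3-{2-[(2E)-3,7-dimethylocta-2,6-dien-1-yl]-4-methoxy-3-(methoxymethoxy)phenyl}-1-[4-methoxy-2-(methoxymethoxy)-3-(3-methylbut-2-en-1-yl)-6-(triisopropylsilyloxy)phenyl]prop-2-en-1-one
Product: 16 [(2R,3S)-3-{2-[(2E)-3,7-dimethylocta-2,6-dien-1-yl]-4-methoxy-3-(methoxymethoxy)phenyl}oxiran-2-yl][4-methoxy-2-(methoxymethoxy)-3-(3-methylbut-2-en-1-yl)-6-(triisopropylsilyloxy)phenyl]methanone
Conditions: poly-L-leucine (preactivated), urea–H2O2, DBU, THF, rt
Reagents that add atoms: urea–hydrogen peroxide, OO.NC(N)=O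
Why: Juliá–Colonna epoxidation, a Weitz–Scheffer nucleophilic epoxidation carried out on a helical poly-amino acid. Hydroperoxide anion, held by the N–H groups at the amino end of the poly-L-leucine helix next to the bound enone, adds to the β-carbon from one face. The resulting peroxy enolate closes the oxirane by 3-exo-tet attack of the α-carbon on the near peroxide oxygen with loss of hydroxide. The closest known reaction type is the poly-leucine epoxidation of chalcones that carry 2'-alkoxy groups. The configuration at the β-carbon (future C2) is set by the catalyst in the conjugate addition, and that at the α-carbon (future C3) follows from the E geometry, because the enolate closes before it can rotate, so only the trans oxirane forms. The step needs enantioface selectivity, which the catalyst supplies, and chemoselectivity, which the substrate supplies: the enone is the only electrophilic alkene and the three trisubstituted alkenes are inert to a nucleophilic oxidant. It also needs the absence of a free phenol; the hindered silyl ether and the water-free medium should keep the Si–O bond intact.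

Step 10
Reactants: 16 [(2R,3S)-3-{2-[(2E)-3,7-dimethylocta-2,6-dien-1-yl]-4-methoxy-3-(methoxymethoxy)phenyl}oxiran-2-yl][4-methoxy-2-(methoxymethoxy)-3-(3-methylbut-2-en-1-yl)-6-(triisopropylsilyloxy)phenyl]methanone
Product: 18 (2R,3R)-2-{2-[(2E)-3,7-dimethylocta-2,6-dien-1-yl]-4-methoxy-3-(methoxymethoxy)phenyl}-3-hydroxy-7-methoxy-5-(methoxymethoxy)-6-(3-methylbut-2-en-1-yl)-2,3-dihydro-4H-chromen-4-one, via free phenol epoxy ketone 17 (not isolated)
Conditions: TBAF, AcOH, THF, 0 °C; then CSA (cat.), CH2Cl2, 0 °C
Reagents that add atoms: none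
Why: Fluoride buffered with acetic acid removes the silyl group and leaves phenol 17 neutral, so base-induced attack at the α-carbon (the benzofuranone pathway) is avoided. Catalytic acid then activates the oxirane at its benzylic carbon, favoured by the para-methoxy group of ring B, and the phenol closes ring C 6-endo with inversion, as in the known acid-mediated cyclisation of 2'-hydroxychalcone oxides to trans-dihydroflavonols. C3 keeps its configuration and makes the 2,3-trans product the favoured one even if the opening has cationic character; any cis isomer is a diastereomer and can be removed at this stage.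

Step 11
Reactants: 18 (2R,3R)-2-{2-[(2E)-3,7-dimethylocta-2,6-dien-1-yl]-4-methoxy-3-(methoxymethoxy)phenyl}-3-hydroxy-7-methoxy-5-(methoxymethoxy)-6-(3-methylbut-2-en-1-yl)-2,3-dihydro-4H-chromen-4-one
Product: 19 (2R,3R)-2-{2-[(2E)-3,7-dimethylocta-2,6-dien-1-yl]-4-methoxy-3-(methoxymethoxy)phenyl}-7-methoxy-5-(methoxymethoxy)-6-(3-methylbut-2-en-1-yl)-4-oxo-3,4-dihydro-2H-chromen-3-yl acetate
Conditions: Ac2O, pyridine, DMAP (cat.), CH2Cl2, 0 °C → rt
Reagents that add atoms: acetic anhydride, CC(=O)OC(C)=O
Why: Acetylation of the only free hydroxyl turns the C3 oxygen into a better leaving group for electron-transfer cleavage; mild amine base at room temperature does not open ring C.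

Step 12
Reactants: 19 (2R,3R)-2-{2-[(2E)-3,7-dimethylocta-2,6-dien-1-yl]-4-methoxy-3-(methoxymethoxy)phenyl}-7-methoxy-5-(methoxymethoxy)-6-(3-methylbut-2-en-1-yl)-4-oxo-3,4-dihydro-2H-chromen-3-yl acetate
Product: 20 (2S)-2-{2-[(2E)-3,7-dimethylocta-2,6-dien-1-yl]-4-methoxy-3-(methoxymethoxy)phenyl}-7-methoxy-5-(methoxymethoxy)-6-(3-methylbut-2-en-1-yl)-2,3-dihydro-4H-chromen-4-one
Conditions: SmI2 (2.5 equiv), THF–MeOH, −78 °C
Reagents that add atoms: none
Why: SmI2 reduction of an α-acyloxy ketone: two single-electron transfers to the carbonyl expel acetate and give the samarium enolate, which methanol protonates at −78 °C before it can eliminate the ring oxygen. C2 is not involved; with the C3 oxygen gone its descriptor changes from R to S with no change in space.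

Step 13
Reactants: 20 (2S)-2-{2-[(2E)-3,7-dimethylocta-2,6-dien-1-yl]-4-methoxy-3-(methoxymethoxy)phenyl}-7-methoxy-5-(methoxymethoxy)-6-(3-methylbut-2-en-1-yl)-2,3-dihydro-4H-chromen-4-one
Product: 21 (2S)-2-{2-[(2E)-3,7-dimethylocta-2,6-dien-1-yl]-3-hydroxy-4-methoxyphenyl}-5-hydroxy-7-methoxy-6-(3-methylbut-2-en-1-yl)-2,3-dihydro-4H-chromen-4-one
Conditions: 3 M aq. HCl, MeOH, rt → 40 °C
Reagents that add atoms: none
Why: Acid-catalysed cleavage of both aryl methoxymethyl ethers in methanol, the usual last step for prenylated flavanones. Dilute acid near room temperature is chosen so that neither side chain cyclises onto its neighbouring phenol and C2 is not ionised; no base is used because the free 5-hydroxyflavanone would racemise through the chalcone.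

## Compound list

1 | 1-(2,6-dihydroxy-4-methoxyphenyl)ethan-1-one | CC(=O)c1c(O)cc(OC)cc1O | starting material
2 | 1-[2-hydroxy-4-methoxy-6-(methoxymethoxy)phenyl]ethan-1-one | CC(=O)c1c(O)cc(OC)cc1OCOC | intermediate
3 | 1-bromo-3-methylbut-2-ene (prenyl bromide) | CC(C)=CCBr | starting material
4 | 1-[4-methoxy-2-(methoxymethoxy)-6-(3-methylbut-2-en-1-yloxy)phenyl]ethan-1-one | CC(=O)c1c(OCC=C(C)C)cc(OC)cc1OCOC | intermediate
5 | 1-[6-hydroxy-4-methoxy-2-(methoxymethoxy)-3-(3-methylbut-2-en-1-yl)phenyl]ethan-1-one | CC(=O)c1c(O)cc(OC)c(CC=C(C)C)c1OCOC | intermediate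
6 | 2-bromo-3-hydroxy-4-methoxybenzaldehyde | COc1ccc(C=O)c(Br)c1O | starting material
7 | 2-bromo-3-(dimethoxymethyl)-6-methoxyphenol | COc1ccc(C(OC)OC)c(Br)c1O | intermediate
8 | 2-bromo-1-(dimethoxymethyl)-4-methoxy-3-(methoxymethoxy)benzene | COc1ccc(C(OC)OC)c(Br)c1OCOC | intermediate
9 | (2E)-1-bromo-3,7-dimethylocta-2,6-diene (geranyl bromide) | BrC/C=C(\C)CCC=C(C)C | starting material
10 | [6-(dimethoxymethyl)-3-methoxy-2-(methoxymethoxy)phenyl]lithium | COc1ccc(C(OC)OC)c([Li])c1OCOC | intermediate (not isolated)
11 | [6-(dimethoxymethyl)-3-methoxy-2-(methoxymethoxy)phenyl]copper | COc1ccc(C(OC)OC)c([Cu])c1OCOC | intermediate (not isolated)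
12 | 1-(dimethoxymethyl)-2-[(2E)-3,7-dimethylocta-2,6-dien-1-yl]-4-methoxy-3-(methoxymethoxy)benzene | COc1ccc(C(OC)OC)c(C/C=C(\C)CCC=C(C)C)c1OCOC | intermediate (not isolated)
13 | 2-[(2E)-3,7-dimethylocta-2,6-dien-1-yl]-4-methoxy-3-(methoxymethoxy)benzaldehyde | COc1ccc(C=O)c(C/C=C(\C)CCC=C(C)C)c1OCOC | intermediate
14 | (2E)-3-{2-[(2E)-3,7-dimethylocta-2,6-dien-1-yl]-4-methoxy-3-(methoxymethoxy)phenyl}-1-[6-hydroxy-4-methoxy-2-(methoxymethoxy)-3-(3-methylbut-2-en-1-yl)phenyl]prop-2-en-1-one | COc1cc(O)c(C(=O)/C=C/c2ccc(OC)c(OCOC)c2C/C=C(\C)CCC=C(C)C)c(OCOC)c1CC=C(C)C | intermediate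
15 | (2E)-3-{2-[(2E)-3,7-dimethylocta-2,6-dien-1-yl]-4-methoxy-3-(methoxymethoxy)phenyl}-1-[4-methoxy-2-(methoxymethoxy)-3-(3-methylbut-2-en-1-yl)-6-(triisopropylsilyloxy)phenyl]prop-2-en-1-one | COc1cc(O[Si](C(C)C)(C(C)C)C(C)C)c(C(=O)/C=C/c2ccc(OC)c(OCOC)c2C/C=C(\C)CCC=C(C)C)c(OCOC)c1CC=C(C)C | intermediate
16 | [(2R,3S)-3-{2-[(2E)-3,7-dimethylocta-2,6-dien-1-yl]-4-methoxy-3-(methoxymethoxy)phenyl}oxiran-2-yl][4-methoxy-2-(methoxymethoxy)-3-(3-methylbut-2-en-1-yl)-6-(triisopropylsilyloxy)phenyl]methanone | COc1cc(O[Si](C(C)C)(C(C)C)C(C)C)c(C(=O)[C@@H]2O[C@H]2c3ccc(OC)c(OCOC)c3C/C=C(\C)CCC=C(C)C)c(OCOC)c1CC=C(C)C | intermediate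
17 | [(2R,3S)-3-{2-[(2E)-3,7-dimethylocta-2,6-dien-1-yl]-4-methoxy-3-(methoxymethoxy)phenyl}oxiran-2-yl][6-hydroxy-4-methoxy-2-(methoxymethoxy)-3-(3-methylbut-2-en-1-yl)phenyl]methanone | COc1cc(O)c(C(=O)[C@@H]2O[C@H]2c3ccc(OC)c(OCOC)c3C/C=C(\C)CCC=C(C)C)c(OCOC)c1CC=C(C)C | intermediate (not isolated)
18 | (2R,3R)-2-{2-[(2E)-3,7-dimethylocta-2,6-dien-1-yl]-4-methoxy-3-(methoxymethoxy)phenyl}-3-hydroxy-7-methoxy-5-(methoxymethoxy)-6-(3-methylbut-2-en-1-yl)-2,3-dihydro-4H-chromen-4-one | COc1ccc([C@@H]2[C@@H](O)C(=O)c3c(cc(OC)c(CC=C(C)C)c3OCOC)O2)c(C/C=C(\C)CCC=C(C)C)c1OCOC | intermediate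
19 | (2R,3R)-2-{2-[(2E)-3,7-dimethylocta-2,6-dien-1-yl]-4-methoxy-3-(methoxymethoxy)phenyl}-7-methoxy-5-(methoxymethoxy)-6-(3-methylbut-2-en-1-yl)-4-oxo-3,4-dihydro-2H-chromen-3-yl acetate | COc1ccc([C@@H]2[C@@H](OC(C)=O)C(=O)c3c(cc(OC)c(CC=C(C)C)c3OCOC)O2)c(C/C=C(\C)CCC=C(C)C)c1OCOC | intermediate
20 | (2S)-2-{2-[(2E)-3,7-dimethylocta-2,6-dien-1-yl]-4-methoxy-3-(methoxymethoxy)phenyl}-7-methoxy-5-(methoxymethoxy)-6-(3-methylbut-2-en-1-yl)-2,3-dihydro-4H-chromen-4-one | COc1ccc([C@@H]2CC(=O)c3c(cc(OC)c(CC=C(C)C)c3OCOC)O2)c(C/C=C(\C)CCC=C(C)C)c1OCOC | intermediate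
21 | (2S)-2-{2-[(2E)-3,7-dimethylocta-2,6-dien-1-yl]-3-hydroxy-4-methoxyphenyl}-5-hydroxy-7-methoxy-6-(3-methylbut-2-en-1-yl)-2,3-dihydro-4H-chromen-4-one | COc1ccc([C@@H]2CC(=O)c3c(cc(OC)c(CC=C(C)C)c3O)O2)c(C/C=C(\C)CCC=C(C)C)c1O | target

## Step count and risks

Total: 13 steps. Longest linear sequence: 10 steps (1 → 21 through steps 1–3 and 7–13; the ring B branch, steps 4–6, joins at step 7 and is equally long).

Step 9 (key step). Both aryl groups of 15 carry ortho substituents, which twist the enone and may lead to slow turnover and poor facial selectivity on the helix. The second danger is loss of the aryl silyl ether to hydroperoxide anion, after which a phenoxide would attack the new oxirane at the α-carbon and give the five-membered ring.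

The fallback leaves basic peroxide altogether and sets out from 15:
- Luche reduction (NaBH4, CeCl3·7H2O, MeOH, 0 °C) should give the racemic allylic alcohol (2E)-3-{2-[(2E)-3,7-dimethylocta-2,6-dien-1-yl]-4-methoxy-3-(methoxymethoxy)phenyl}-1-[4-methoxy-2-(methoxymethoxy)-3-(3-methylbut-2-en-1-yl)-6-(triisopropylsilyloxy)phenyl]prop-2-en-1-ol F1.
- Sharpless kinetic resolution (Ti(OiPr)4, L-(+)-diisopropyl tartrate, t-BuOOH, 4 Å sieves, CH2Cl2, −20 °C) should epoxidise only the allylic-alcohol alkene of the fast-reacting (R)-enantiomer. The product is the erythro epoxy alcohol (S)-[(2S,3S)-3-{2-[(2E)-3,7-dimethylocta-2,6-dien-1-yl]-4-methoxy-3-(methoxymethoxy)phenyl}oxiran-2-yl][4-methoxy-2-(methoxymethoxy)-3-(3-methylbut-2-en-1-yl)-6-(triisopropylsilyloxy)phenyl]methanol F2.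
- Dess–Martin oxidation buffered with NaHCO3 returns to the route at 16.
- The price is at most half of the material and an acid-sensitive aryl epoxy alcohol in contact with a titanium alkoxide.

Step 10. Three processes compete with the wanted closure: attack of the oxygen at the α-carbon if any phenoxide survives, a 1,2-aroyl shift of the acid-activated oxirane (Meinwald rearrangement), and capture of a benzylic cation by the ortho geranyl alkene. Partial ionisation would also let some cis product form.

The fallback removes the oxirane before ring closure and sets out from 16: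
- SmI2 (THF–MeOH, −90 °C) should cleave the Cα–O bond of the epoxy ketone to the β-hydroxy ketone (3R)-3-{2-[(2E)-3,7-dimethylocta-2,6-dien-1-yl]-4-methoxy-3-(methoxymethoxy)phenyl}-3-hydroxy-1-[4-methoxy-2-(methoxymethoxy)-3-(3-methylbut-2-en-1-yl)-6-(triisopropylsilyloxy)phenyl]propan-1-one F3.
- TBAF with AcOH should free the phenol (3R)-3-{2-[(2E)-3,7-dimethylocta-2,6-dien-1-yl]-4-methoxy-3-(methoxymethoxy)phenyl}-3-hydroxy-1-[6-hydroxy-4-methoxy-2-(methoxymethoxy)-3-(3-methylbut-2-en-1-yl)phenyl]propan-1-one F4.
- Mitsunobu etherification (PPh3, DIAD, THF, 0 °C) should close ring C with inversion and return to the route at 20, bypassing 18 and 19.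
- It is not the first choice because the benzylic carbinol can ionise or dehydrate and no C3 centre guards the outcome.

Step 12. The samarium enolate has the ring oxygen in the β-position. Elimination of the aryloxide would open ring C to the chalcone, and reclosure would erase C2; reduction of the aryl ketone itself is a lesser risk.

The fallback replaces the enolate by a radical and sets out from 18:
- 1,1'-Thiocarbonyldiimidazole with DMAP should give O-[(2R,3R)-2-{2-[(2E)-3,7-dimethylocta-2,6-dien-1-yl]-4-methoxy-3-(methoxymethoxy)phenyl}-7-methoxy-5-(methoxymethoxy)-6-(3-methylbut-2-en-1-yl)-4-oxo-3,4-dihydro-2H-chromen-3-yl] 1H-imidazole-1-carbothioate F5.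
- Barton–McCombie reduction (Bu3SnH at high concentration, AIBN, toluene, 80 °C) returns to the route at 20. A C3 radical has no tendency to expel the aryloxy group.

Step 3. The rearrangement may stop at the ortho stage by tautomerisation, which leaves a branched 1,1-dimethylallyl group on the carbon between the two oxygens, and the long heating may cost the acetal ether.

The fallback gives up the rearrangement and sets out from 1:
- C-Prenylation with 3 (DBU, THF) should give 1-[2,6-dihydroxy-4-methoxy-3-(3-methylbut-2-en-1-yl)phenyl]ethan-1-one F6.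
- Silylation of the less hindered hydroxyl (TIPSCl, imidazole, DMF) should give 1-[2-hydroxy-4-methoxy-3-(3-methylbut-2-en-1-yl)-6-(triisopropylsilyloxy)phenyl]ethan-1-one F7.
- Etherification of the remaining hindered hydroxyl (NaH, MOMCl, DMF, 0 °C) should give 1-[4-methoxy-2-(methoxymethoxy)-3-(3-methylbut-2-en-1-yl)-6-(triisopropylsilyloxy)phenyl]ethan-1-one F8.
- TBAF with AcOH returns to the route at 5.
- This route is a step longer and rests on steric differentiation of the two phenols.

Step 6. The arylcopper may attack the γ-carbon of 9 (SN2′), which gives the branched chain; homocoupling and protonation of the aryllithium are further losses.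

The fallback exchanges the roles of the partners and sets out from 6:
- Etherification (MOMCl, i-Pr2NEt) should give 2-bromo-4-methoxy-3-(methoxymethoxy)benzaldehyde F9.
- Stille coupling with tributyl[(2E)-3,7-dimethylocta-2,6-dien-1-yl]stannane (Pd(PPh3)4, a zerovalent palladium complex; CsF, DMF, 80 °C) returns to the route at 13. It needs no acetal and no organolithium, and the ortho formyl group aids oxidative addition.
- Control of linear against branched coupling is less assured than in the copper route.

## Further compounds

F1 | step 9 | (2E)-3-{2-[(2E)-3,7-dimethylocta-2,6-dien-1-yl]-4-methoxy-3-(methoxymethoxy)phenyl}-1-[4-methoxy-2-(methoxymethoxy)-3-(3-methylbut-2-en-1-yl)-6-(triisopropylsilyloxy)phenyl]prop-2-en-1-ol (racemic) | COc1cc(O[Si](C(C)C)(C(C)C)C(C)C)c(C(O)/C=C/c2ccc(OC)c(OCOC)c2C/C=C(\C)CCC=C(C)C)c(OCOC)c1CC=C(C)C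
F2 | step 9 | (S)-[(2S,3S)-3-{2-[(2E)-3,7-dimethylocta-2,6-dien-1-yl]-4-methoxy-3-(methoxymethoxy)phenyl}oxiran-2-yl][4-methoxy-2-(methoxymethoxy)-3-(3-methylbut-2-en-1-yl)-6-(triisopropylsilyloxy)phenyl]methanol | COc1cc(O[Si](C(C)C)(C(C)C)C(C)C)c([C@H](O)[C@@H]2O[C@H]2c3ccc(OC)c(OCOC)c3C/C=C(\C)CCC=C(C)C)c(OCOC)c1CC=C(C)C
F3 | step 10 | (3R)-3-{2-[(2E)-3,7-dimethylocta-2,6-dien-1-yl]-4-methoxy-3-(methoxymethoxy)phenyl}-3-hydroxy-1-[4-methoxy-2-(methoxymethoxy)-3-(3-methylbut-2-en-1-yl)-6-(triisopropylsilyloxy)phenyl]propan-1-one | COc1cc(O[Si](C(C)C)(C(C)C)C(C)C)c(C(=O)C[C@@H](O)c2ccc(OC)c(OCOC)c2C/C=C(\C)CCC=C(C)C)c(OCOC)c1CC=C(C)C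
F4 | step 10 | (3R)-3-{2-[(2E)-3,7-dimethylocta-2,6-dien-1-yl]-4-methoxy-3-(methoxymethoxy)phenyl}-3-hydroxy-1-[6-hydroxy-4-methoxy-2-(methoxymethoxy)-3-(3-methylbut-2-en-1-yl)phenyl]propan-1-one | COc1cc(O)c(C(=O)C[C@@H](O)c2ccc(OC)c(OCOC)c2C/C=C(\C)CCC=C(C)C)c(OCOC)c1CC=C(C)C
F5 | step 12 | O-[(2R,3R)-2-{2-[(2E)-3,7-dimethylocta-2,6-dien-1-yl]-4-methoxy-3-(methoxymethoxy)phenyl}-7-methoxy-5-(methoxymethoxy)-6-(3-methylbut-2-en-1-yl)-4-oxo-3,4-dihydro-2H-chromen-3-yl] 1H-imidazole-1-carbothioate | COc1ccc([C@@H]2[C@@H](OC(=S)n4ccnc4)C(=O)c3c(cc(OC)c(CC=C(C)C)c3OCOC)O2)c(C/C=C(\C)CCC=C(C)C)c1OCOC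
F6 | step 3 | 1-[2,6-dihydroxy-4-methoxy-3-(3-methylbut-2-en-1-yl)phenyl]ethan-1-one | CC(=O)c1c(O)cc(OC)c(CC=C(C)C)c1O
F7 | step 3 | 1-[2-hydroxy-4-methoxy-3-(3-methylbut-2-en-1-yl)-6-(triisopropylsilyloxy)phenyl]ethan-1-one | CC(=O)c1c(O[Si](C(C)C)(C(C)C)C(C)C)cc(OC)c(CC=C(C)C)c1O
F8 | step 3 | 1-[4-methoxy-2-(methoxymethoxy)-3-(3-methylbut-2-en-1-yl)-6-(triisopropylsilyloxy)phenyl]ethan-1-one | CC(=O)c1c(O[Si](C(C)C)(C(C)C)C(C)C)cc(OC)c(CC=C(C)C)c1OCOC
F9 | step 6 | 2-bromo-4-methoxy-3-(methoxymethoxy)benzaldehyde | COc1ccc(C=O)c(Br)c1OCOC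
A1 | alternative 1 | 5-(tert-butyldimethylsilyloxy)-2-[3-(tert-butyldimethylsilyloxy)-4-methoxyphenyl]-7-methoxy-4-methylidene-6-(3-methylbut-2-en-1-yl)-4H-1,3-benzodioxine (racemic) | C=C1OC(c2ccc(OC)c(O[Si](C)(C)C(C)(C)C)c2)Oc2cc(OC)c(CC=C(C)C)c(O[Si](C)(C)C(C)(C)C)c21
A2 | alternative 1 | (2S)-5-(tert-butyldimethylsilyloxy)-2-[3-(tert-butyldimethylsilyloxy)-4-methoxyphenyl]-7-methoxy-6-(3-methylbut-2-en-1-yl)-2,3-dihydro-4H-chromen-4-one | COc1ccc([C@@H]2CC(=O)c3c(cc(OC)c(CC=C(C)C)c3O[Si](C)(C)C(C)(C)C)O2)cc1O[Si](C)(C)C(C)(C)C
A3 | alternative 2 | 6-[(3E)-4-{2-[(2E)-3,7-dimethylocta-2,6-dien-1-yl]-4-methoxy-3-(methoxymethoxy)phenyl}-2-oxobut-3-en-1-yl]-4-methoxy-5-(3-methylbut-2-en-1-yl)-2H-pyran-2-one | COC1=CC(=O)OC(CC(=O)/C=C/c2ccc(OC)c(OCOC)c2C/C=C(\C)CCC=C(C)C)=C1CC=C(C)C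
A4 | alternative 2 | (2E)-1-[2,6-dihydroxy-4-methoxy-3-(3-methylbut-2-en-1-yl)phenyl]-3-{2-[(2E)-3,7-dimethylocta-2,6-dien-1-yl]-4-methoxy-3-(methoxymethoxy)phenyl}prop-2-en-1-one | COc1cc(O)c(C(=O)/C=C/c2ccc(OC)c(OCOC)c2C/C=C(\C)CCC=C(C)C)c(O)c1CC=C(C)C
A5 | alternative 3 | 5-methoxy-3-(methoxymethoxy)-4-(3-methylbut-2-en-1-yl)-2-(trimethylsilyl)phenyl trifluoromethanesulfonate | COCOc1c([Si](C)(C)C)c(OS(=O)(=O)C(F)(F)F)cc(OC)c1CC=C(C)C
A6 | alternative 3 | (3R)-3-(tert-butyldimethylsilyloxy)-3-{2-[(2E)-3,7-dimethylocta-2,6-dien-1-yl]-4-methoxy-3-(methoxymethoxy)phenyl}propanoic acid | COc1ccc([C@H](O[Si](C)(C)C(C)(C)C)CC(=O)O)c(C/C=C(\C)CCC=C(C)C)c1OCOC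
A7 | alternative 3 | (3R)-3-(tert-butyldimethylsilyloxy)-3-{2-[(2E)-3,7-dimethylocta-2,6-dien-1-yl]-4-methoxy-3-(methoxymethoxy)phenyl}-1-[2-hydroxy-4-methoxy-6-(methoxymethoxy)-5-(3-methylbut-2-en-1-yl)phenyl]propan-1-one | COc1ccc([C@H](O[Si](C)(C)C(C)(C)C)CC(=O)c2c(O)cc(OC)c(CC=C(C)C)c2OCOC)c(C/C=C(\C)CCC=C(C)C)c1OCOC
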